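**Plan**

- Cuts: ring D at the lactol C–O bond. Ring C at the ester O–C(aryl) bond on ring B and at the ether O–C(aryl) bond on ring A. Ring B at two C–C bonds, C(OH)–C(CHO) and C(O-ether)–C(O-ester).
- Enabling feature: ring B is hexasubstituted, and its phenol carbon lies para to its diaryl-ether carbon. These two C–O carbons correspond to C2 (exocyclic oxygen) and C5 (ring oxygen) of a 2-siloxyfuran. The lactone-carbonyl and lactol carbons sit on furan C3 and C4, and the formyl-bearing and ester-oxygen carbons are the two carbons of an ynoate.
- Forward order: butenolide, siloxyfuran, ring B by cycloaddition and aromatisation, ester to formyl. Ring A, built separately by directed metalation, is joined by SNAr. Ring C closes by copper-catalysed carboxylate–aryl bromide coupling, and ring D closes in the final acid deprotection.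
- Stereochemistry: the only stereocentre, the (S)-lactol carbon, arises as a racemate on ring D closure. It is secured by resolution on a chiral stationary phase, and the (R)-form can be recycled by racemisation.

Key step: step 4

Assumption: the lactol carbon is a hemiacylal that can racemise through its ring-opened formyl acid tautomer. It is taken to be configurationally stable long enough in cold, weakly acidic, alcohol-free media for the (S)-enantiomer to be separated, handled and stored as a solid.

Step 1
Reactants: 1 3-bromo-1,1-dimethoxypropan-2-one; 2 mono-tert-butyl malonate (3-tert-butoxy-3-oxopropanoic acid)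
Product: 4 tert-butyl 4-(dimethoxymethyl)-2-oxo-2,5-dihydrofuran-3-carboxylate, via keto diester 3 (not isolated)
Conditions: KHCO3, DMF, rt; then DBU, 0 °C to rt
Reagents that add atoms: none
Why: SN2 displacement of the alpha-bromo ketone by the half-ester carboxylate gives 3, whose acidic CH2 then adds to the acetal-activated ketone and loses water (intramolecular Knoevenagel condensation, 5-exo-trig), the standard entry to 3-alkoxycarbonyl-4-substituted butenolides; no stereocentre is formed.

Step 2
Reactants: 4 tert-butyl 4-(dimethoxymethyl)-2-oxo-2,5-dihydrofuran-3-carboxylate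
Product: 5 tert-butyl 4-(dimethoxymethyl)-2-(triisopropylsilyloxy)furan-3-carboxylate
Conditions: TIPSOTf, Et3N, CH2Cl2, 0 °C
Reagents that add atoms: triisopropylsilyl trifluoromethanesulfonate, CC(C)[Si](OS(=O)(=O)C(F)(F)F)(C(C)C)C(C)C
Why: Soft enolisation with a silyl triflate and a tertiary amine is the usual way from butenolides to 2-siloxyfurans, the gamma-protons of 4 being strongly acidified by the alkylidene malonate unit, while excess amine and the electron-poor surroundings of the acetal should keep it from being ionised.

Step 3
Reactants: 6 methyl propiolate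
Product: 7 methyl 3-bromopropiolate
Conditions: NBS, AgNO3 (10 mol %), acetone, rt
Reagents that add atoms: N-bromosuccinimide, O=C1CCC(=O)N1Br
Why: Silver-catalysed electrophilic bromination of the terminal alkyne C–H with NBS is the established preparation of 3-bromopropiolates.

Step 4
Reactants: 5 tert-butyl 4-(dimethoxymethyl)-2-(triisopropylsilyloxy)furan-3-carboxylate; 7 methyl 3-bromopropiolate
Product: 9 1-tert-butyl 3-methyl 4-bromo-6-(dimethoxymethyl)-5-hydroxy-2-(triisopropylsilyloxy)benzene-1,3-dicarboxylate, via oxanorbornadiene 8 (not isolated)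
Conditions: 7 (1.5 equiv), 2,6-di-tert-butylpyridine (10 mol %), toluene, 90 °C, sealed tube
Reagents that add atoms: none
Why: The diene of 5 (furan C2 to C5) adds across the triple bond of 7 in a thermal, strongly asynchronous [4+2] cycloaddition that closes ring B as a six-membered carbocycle in intermolecular fashion, joining furan C5 to the bromine-bearing carbon and furan C2 to the ester-bearing carbon to give 8. In 8 the bridge C–O bond at the siloxy bridgehead ionises under the push of the silyloxy oxygen, and loss of the proton at the other bridgehead aromatises the ring, so the former furan oxygen ends as the free phenol para to OTIPS. The closest known reaction types are the Diels–Alder/bridge-opening aromatisation of 2-siloxy- and 2-alkoxyfurans with acetylenic esters and the regioselective cycloaddition of 3-bromopropiolates to 2-substituted furans. The only selectivity needed is regiochemical, and it is secured by the siloxy group, which places the largest HOMO coefficient on the unsubstituted C5 so that this carbon pairs with the beta carbon of the ynoate, the one that carries bromine. The two bridgehead stereocentres of 8 form as a racemate and vanish on aromatisation, so no stereocontrol is required. The non-polar solvent disfavours an ionic addition–elimination at the C–Br carbon, and the hindered base intercepts traces of acid that would strip the acetal next to the new phenol.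

Step 5
Reactants: 9 1-tert-butyl 3-methyl 4-bromo-6-(dimethoxymethyl)-5-hydroxy-2-(triisopropylsilyloxy)benzene-1,3-dicarboxylate
Product: 10 tert-butyl 4-bromo-6-(dimethoxymethyl)-5-hydroxy-3-(hydroxymethyl)-2-(triisopropylsilyloxy)benzoate
Conditions: i-Bu2AlH (3.5 equiv), THF–toluene, −78 to −40 °C; aq. potassium sodium tartrate
Reagents that add atoms: none
Why: In this hydride reduction of an ester to the primary alcohol the methyl ester is attacked much faster than the di-ortho-substituted tert-butyl ester, the phenol merely consumes one equivalent of hydride, and low temperature in a donor solvent tempers the Lewis acidity of aluminium towards the acetal.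

Step 6
Reactants: 10 tert-butyl 4-bromo-6-(dimethoxymethyl)-5-hydroxy-3-(hydroxymethyl)-2-(triisopropylsilyloxy)benzoate
Product: 11 tert-butyl 4-bromo-6-(dimethoxymethyl)-3-formyl-5-hydroxy-2-(triisopropylsilyloxy)benzoate
Conditions: MnO2 (excess), CH2Cl2, rt
Reagents that add atoms: none
Why: Heterogeneous MnO2 oxidation is selective for benzylic alcohols and runs under neutral conditions that should spare the aryl silyl ether, the acetal and the electron-poor phenol.

Step 7
Reactants: 12 3-fluoro-5-methylphenol
Product: 13 1-fluoro-3-(methoxymethoxy)-5-methylbenzene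
Conditions: NaH, MOMCl, THF, 0 °C to rt
Reagents that add atoms: chloromethyl methyl ether, COCCl
Why: Williamson-type O-alkylation of the phenoxide installs a group that directs the later metalation, resists bases and organolithiums, and falls off in the final acid step.

Step 8
Reactants: 13 1-fluoro-3-(methoxymethoxy)-5-methylbenzene
Product: 14 2-bromo-1-fluoro-5-(methoxymethoxy)-3-methylbenzene
Conditions: NBS, MeCN, 0 °C to rt
Reagents that add atoms: N-bromosuccinimide, O=C1CCC(=O)N1Br
Why: Electrophilic aromatic bromination with NBS in acetonitrile goes para to the strongest donor, the alkoxy group, as it does with other 3,5-disubstituted aryl ethers, which places bromine between F and CH3 without generating acid that would harm the MOM ether.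

Step 9
Reactants: 14 2-bromo-1-fluoro-5-(methoxymethoxy)-3-methylbenzene
Product: 16 3-bromo-2-fluoro-6-(methoxymethoxy)-4-methylbenzaldehyde, via aryllithium 15 (not isolated)
Conditions: LiN(i-Pr)2, THF, −78 °C; DMF; AcOH
Reagents that add atoms: N,N-dimethylformamide, CN(C)C=O; for the intermediate only: lithium diisopropylamide, [Li]N(C(C)C)C(C)C
Why: In this directed ortho-metalation the C–H flanked by F and OMOM is by far the most acidic site, the amide base does not exchange the bromide, no hydrogen ortho to bromine is available for a halogen dance, and DMF formylates the lithiated carbon.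

Step 10
Reactants: 16 3-bromo-2-fluoro-6-(methoxymethoxy)-4-methylbenzaldehyde
Product: 19 2-fluoro-3-formyl-4-(methoxymethoxy)-6-methylbenzoic acid, via lithium amino alkoxide 17 (not isolated), via aryllithium 18 (not isolated)
Conditions: morpholine, n-BuLi, THF, −78 °C, then 16; n-BuLi, −78 °C; CO2; 1 M HCl to pH 3, 0 °C
Reagents that add atoms: carbon dioxide, O=C=O; for the intermediates only: morpholine, C1COCCN1, and n-butyllithium, [Li]CCCC
Why: Addition of lithium morpholide masks the aldehyde in situ as an alpha-amino alkoxide, a known device for bromobenzaldehydes, so that bromine–lithium exchange and carboxylation can follow in the same flask, and at −78 °C the ortho-fluoro aryllithium should not lose LiF.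

Step 11
Reactants: 19 2-fluoro-3-formyl-4-(methoxymethoxy)-6-methylbenzoic acid
Product: 20 allyl 2-fluoro-3-formyl-4-(methoxymethoxy)-6-methylbenzoate
Conditions: allyl bromide, KHCO3, DMF, rt
Reagents that add atoms: allyl bromide, C=CCBr
Why: SN2 alkylation of the carboxylate bypasses attack at the hindered carbonyl carbon, and the weak base leaves the activated C–F bond untouched.

Step 12
Reactants: 11 tert-butyl 4-bromo-6-(dimethoxymethyl)-3-formyl-5-hydroxy-2-(triisopropylsilyloxy)benzoate; 20 allyl 2-fluoro-3-formyl-4-(methoxymethoxy)-6-methylbenzoate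
Product: 22 tert-butyl 5-[2-(allyloxycarbonyl)-6-formyl-5-(methoxymethoxy)-3-methylphenoxy]-4-bromo-6-(dimethoxymethyl)-3-formyl-2-hydroxybenzoate, via silyl ether 21 (not isolated)
Conditions: Cs2CO3, DMF, 60 °C, Ar; AcOH
Reagents that add atoms: none
Why: In this nucleophilic aromatic substitution (addition–elimination) the C–F carbon of 20 is flanked by formyl and ester groups that stabilise the Meisenheimer adduct while OMOM is meta to it, the only free OH of 11 is the nucleophile, and the fluoride released then strips the activated aryl TIPS ether to a phenoxide that is flanked by two carbonyl groups and is too stabilised to compete for 20.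

Step 13
Reactants: 22 tert-butyl 5-[2-(allyloxycarbonyl)-6-formyl-5-(methoxymethoxy)-3-methylphenoxy]-4-bromo-6-(dimethoxymethyl)-3-formyl-2-hydroxybenzoate
Product: 23 tert-butyl 5-[2-(allyloxycarbonyl)-6-formyl-5-(methoxymethoxy)-3-methylphenoxy]-4-bromo-6-(dimethoxymethyl)-3-formyl-2-(methoxymethoxy)benzoate
Conditions: MOMCl, K2CO3, DMF, 0 °C to rt
Reagents that add atoms: chloromethyl methyl ether, COCCl
Why: O-alkylation of the acidic phenol with the highly reactive chloromethyl ether caps it, which keeps ring B electron-poor and removes a copper-chelating salicylaldehyde unit before ring C is closed.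

Step 14
Reactants: 23 tert-butyl 5-[2-(allyloxycarbonyl)-6-formyl-5-(methoxymethoxy)-3-methylphenoxy]-4-bromo-6-(dimethoxymethyl)-3-formyl-2-(methoxymethoxy)benzoate
Product: 24 2-[2-bromo-5-(tert-butoxycarbonyl)-6-(dimethoxymethyl)-3-formyl-4-(methoxymethoxy)phenoxy]-3-formyl-4-(methoxymethoxy)-6-methylbenzoic acid
Conditions: Pd(PPh3)4 (5 mol %), PhNHMe, THF, rt
Reagents that add atoms: none
Why: In this Tsuji–Trost-type allyl transfer zerovalent palladium ionises the allyl ester at room temperature and N-methylaniline traps the allyl unit, under neutral conditions at which the di-ortho-substituted aryl bromide should not undergo oxidative addition and the weakly nucleophilic amine leaves the aldehydes alone.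

Step 15
Reactants: 24 2-[2-bromo-5-(tert-butoxycarbonyl)-6-(dimethoxymethyl)-3-formyl-4-(methoxymethoxy)phenoxy]-3-formyl-4-(methoxymethoxy)-6-methylbenzoic acid
Product: 25 tert-butyl 6-(dimethoxymethyl)-4,9-diformyl-3,8-bis(methoxymethoxy)-1-methyl-11-oxo-11H-dibenzo[b,e][1,4]dioxepine-7-carboxylate
Conditions: CuI (20 mol %), 1,10-phenanthroline (40 mol %), Cs2CO3, DMF, 100 °C
Reagents that add atoms: none
Why: The intramolecular Ullmann-type coupling of a carboxylate with an aryl bromide, known for the closure of biaryl lactones, here closes the seven-membered ring C, helped by a bromide that is ortho to formyl and para to the ester (activated for oxidative addition and for direct addition–elimination alike) and by the ether oxygen that holds both partners ortho to it.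

Step 16
Reactants: 25 tert-butyl 6-(dimethoxymethyl)-4,9-diformyl-3,8-bis(methoxymethoxy)-1-methyl-11-oxo-11H-dibenzo[b,e][1,4]dioxepine-7-carboxylate
Product: 27 racemic lactol (the target constitution with C6–CH(OH)–O–C(=O)–C7 as ring D), via formyl acid 26 (not isolated)
Conditions: TFA–CH2Cl2–H2O (10:10:1), 0 °C to rt
Reagents that add atoms: water, O
Why: Acidolysis removes the tert-butyl ester, the dimethyl acetal and both MOM ethers in one operation, and 26 then closes ring D by 5-exo-trig addition of the carboxyl OH to the neighbouring aldehyde, since the ring–chain equilibrium of 2-formylbenzoic acids lies on the lactol side; the new stereocentre forms without control, as a racemate.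

Step 17
Reactants: 27 racemic lactol
Product: 28 target, (S)-lactol: 4,9-diformyl-3,8-dihydroxy-1-methyl-11-oxodibenzo[b,e][1,4]dioxepine with the gamma-lactone C6–CH(OH)–O–C(=O)–C7 fused to ring B, lactol carbon S
Conditions: preparative HPLC, immobilised amylose tris(3,5-dimethylphenylcarbamate) phase, MeCN with 0.1 % HCO2H, 5 °C; cold evaporation
Reagents that add atoms: none
Why: Chromatographic resolution on a chiral stationary phase separates the enantiomers by their different adsorption and so delivers the stereocentre of step 16 as the (S)-form (to be assigned by ECD against calculation), the alcohol-free cold eluent avoiding acetal exchange and slowing racemisation, while the (R)-form can be racemised through 26 and fed back.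

**Compound list**

1 | 3-bromo-1,1-dimethoxypropan-2-one | COC(OC)C(=O)CBr | starting material
2 | mono-tert-butyl malonate | CC(C)(C)OC(=O)CC(=O)O | starting material
3 | tert-butyl 3,3-dimethoxy-2-oxopropyl malonate | COC(OC)C(=O)COC(=O)CC(=O)OC(C)(C)C | intermediate
4 | tert-butyl 4-(dimethoxymethyl)-2-oxo-2,5-dihydrofuran-3-carboxylate | COC(OC)C1=C(C(=O)OC(C)(C)C)C(=O)OC1 | intermediate
5 | tert-butyl 4-(dimethoxymethyl)-2-(triisopropylsilyloxy)furan-3-carboxylate | COC(OC)c1coc(O[Si](C(C)C)(C(C)C)C(C)C)c1C(=O)OC(C)(C)C | intermediate
6 | methyl propiolate | C#CC(=O)OC | starting material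
7 | methyl 3-bromopropiolate | COC(=O)C#CBr | intermediate
8 | 6-tert-butyl 2-methyl 3-bromo-5-(dimethoxymethyl)-1-(triisopropylsilyloxy)-7-oxabicyclo[2.2.1]hepta-2,5-diene-2,6-dicarboxylate (racemic) | COC(=O)C1=C(Br)C2OC1(O[Si](C(C)C)(C(C)C)C(C)C)C(C(=O)OC(C)(C)C)=C2C(OC)OC | intermediate
9 | 1-tert-butyl 3-methyl 4-bromo-6-(dimethoxymethyl)-5-hydroxy-2-(triisopropylsilyloxy)benzene-1,3-dicarboxylate | COC(=O)c1c(Br)c(O)c(C(OC)OC)c(C(=O)OC(C)(C)C)c1O[Si](C(C)C)(C(C)C)C(C)C | intermediate
10 | tert-butyl 4-bromo-6-(dimethoxymethyl)-5-hydroxy-3-(hydroxymethyl)-2-(triisopropylsilyloxy)benzoate | CC(C)(C)OC(=O)c1c(C(OC)OC)c(O)c(Br)c(CO)c1O[Si](C(C)C)(C(C)C)C(C)C | intermediate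
11 | tert-butyl 4-bromo-6-(dimethoxymethyl)-3-formyl-5-hydroxy-2-(triisopropylsilyloxy)benzoate | CC(C)(C)OC(=O)c1c(C(OC)OC)c(O)c(Br)c(C=O)c1O[Si](C(C)C)(C(C)C)C(C)C | intermediate
12 | 3-fluoro-5-methylphenol | Cc1cc(O)cc(F)c1 | starting material
13 | 1-fluoro-3-(methoxymethoxy)-5-methylbenzene | COCOc1cc(C)cc(F)c1 | intermediate
14 | 2-bromo-1-fluoro-5-(methoxymethoxy)-3-methylbenzene | COCOc1cc(C)c(Br)c(F)c1 | intermediate
15 | [3-bromo-2-fluoro-6-(methoxymethoxy)-4-methylphenyl]lithium | COCOc1cc(C)c(Br)c(F)c1[Li] | intermediate
16 | 3-bromo-2-fluoro-6-(methoxymethoxy)-4-methylbenzaldehyde | COCOc1cc(C)c(Br)c(F)c1C=O | intermediate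
17 | lithium [3-bromo-2-fluoro-6-(methoxymethoxy)-4-methylphenyl](morpholin-4-yl)methanolate (racemic) | COCOc1cc(C)c(Br)c(F)c1C([O-])N1CCOCC1.[Li+] | intermediate
18 | the 3-lithio analogue of 17 (Li in place of Br; racemic) | COCOc1cc(C)c([Li])c(F)c1C([O-])N1CCOCC1.[Li+] | intermediate
19 | 2-fluoro-3-formyl-4-(methoxymethoxy)-6-methylbenzoic acid | COCOc1cc(C)c(C(=O)O)c(F)c1C=O | intermediate
20 | allyl 2-fluoro-3-formyl-4-(methoxymethoxy)-6-methylbenzoate | COCOc1cc(C)c(C(=O)OCC=C)c(F)c1C=O | intermediate
21 | tert-butyl 5-[2-(allyloxycarbonyl)-6-formyl-5-(methoxymethoxy)-3-methylphenoxy]-4-bromo-6-(dimethoxymethyl)-3-formyl-2-(triisopropylsilyloxy)benzoate | CC(C)(C)OC(=O)c1c(C(OC)OC)c(Oc2c(C=O)c(OCOC)cc(C)c2C(=O)OCC=C)c(Br)c(C=O)c1O[Si](C(C)C)(C(C)C)C(C)C | intermediate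
22 | tert-butyl 5-[2-(allyloxycarbonyl)-6-formyl-5-(methoxymethoxy)-3-methylphenoxy]-4-bromo-6-(dimethoxymethyl)-3-formyl-2-hydroxybenzoate | CC(C)(C)OC(=O)c1c(C(OC)OC)c(Oc2c(C=O)c(OCOC)cc(C)c2C(=O)OCC=C)c(Br)c(C=O)c1O | intermediate
23 | tert-butyl 5-[2-(allyloxycarbonyl)-6-formyl-5-(methoxymethoxy)-3-methylphenoxy]-4-bromo-6-(dimethoxymethyl)-3-formyl-2-(methoxymethoxy)benzoate | CC(C)(C)OC(=O)c1c(C(OC)OC)c(Oc2c(C=O)c(OCOC)cc(C)c2C(=O)OCC=C)c(Br)c(C=O)c1OCOC | intermediate
24 | 2-[2-bromo-5-(tert-butoxycarbonyl)-6-(dimethoxymethyl)-3-formyl-4-(methoxymethoxy)phenoxy]-3-formyl-4-(methoxymethoxy)-6-methylbenzoic acid | CC(C)(C)OC(=O)c1c(C(OC)OC)c(Oc2c(C=O)c(OCOC)cc(C)c2C(=O)O)c(Br)c(C=O)c1OCOC | intermediate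
25 | tert-butyl 6-(dimethoxymethyl)-4,9-diformyl-3,8-bis(methoxymethoxy)-1-methyl-11-oxo-11H-dibenzo[b,e][1,4]dioxepine-7-carboxylate | Cc1cc(OCOC)c(C=O)c2c1C(=O)Oc1c(C=O)c(OCOC)c(C(=O)OC(C)(C)C)c(C(OC)OC)c1O2 | intermediate
26 | 4,6,9-triformyl-3,8-dihydroxy-1-methyl-11-oxo-11H-dibenzo[b,e][1,4]dioxepine-7-carboxylic acid | Cc1cc(O)c(C=O)c2c1C(=O)Oc1c(C=O)c(O)c(C(=O)O)c(C=O)c1O2 | intermediate
27 | racemic lactol (ring D closed, both configurations at the lactol carbon) | Cc1cc(O)c(C=O)c2c1C(=O)Oc1c(C=O)c(O)c3c(c1O2)C(O)OC3=O | intermediate
28 | (S)-lactol, CNP0296574.1 | Cc1cc(O)c(C=O)c2c1C(=O)Oc1c(C=O)c(O)c3c(c1O2)[C@@H](O)OC3=O | target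

**Step count**

- Total step count: 17.
- Longest linear sequence: 11 steps (1, 2, 4, 5, 6, 12–17 from 1). The ring A branch (7–11, then 12–17 from 12) is equally long.

**Steps most likely to fail**

**Step 4.** The polarised siloxyfuran may attack the bromoalkyne in a stepwise ionic manner. Expulsion of bromide and loss of the silyl group could then run faster than formation of the second C–C bond. The fallback sets out from 5 and 6 and comes back at 9. It keeps the same two ring B bonds but brings the halogen in only after the ring exists.
- Heating 5 with methyl propiolate 6 in toluene pairs furan C5 with the beta carbon as before. There is no leaving group on that carbon.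
- This should give the bromine-free oxanorbornadiene F1, which opens and aromatises to the debromo isophthalate F2.
- The only free ring position of F2 is ortho to the new phenol. Electrophilic bromination with NBS (CH2Cl2, 0 °C) can therefore enter only there, which gives 9.

**Step 15.** Protodecarboxylation of the di-ortho-substituted benzoic acid and hydrodebromination may outrun closure of the crowded seven-membered ring. The fallback sets out from 24 and comes back at 25. It replaces the C–O coupling by the classical depsidone closure, an esterification.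
- The bromide is activated by the ortho formyl and para ester groups. It is displaced by the anion of (E)-benzaldoxime (Cs2CO3, DMSO, 80 °C) to give the O-aryl oxime ether F3.
- F3 loses benzonitrile under the same basic conditions and leaves the hydroxy acid F4.
- Dehydrative lactonisation of F4 with DCC (CH2Cl2–toluene, rt) then forms the aryl ester bond of ring C and gives 25.

**Step 17.** Racemisation by ring–chain tautomerism may proceed on the time scale of elution and evaporation, which would erode the separation. The fallback sets out from 27 and comes back at 28. It moves the resolution to configurationally stable acetals.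
- Acid-catalysed exchange of the lactol OH with commercial (R)-1-(2-nitrophenyl)ethanol (cat. camphorsulfonic acid, dioxane, molecular sieves, 60 °C) uses the ready pseudo-ester formation of such depsidone lactols.
- It should give the (S)-acetal F5 and the (R)-acetal F6. These are separated by chromatography or crystallisation, and F6 is re-equilibrated under the same acid conditions.
- Irradiation of F5 at 365 nm (MeCN, 0 °C) cleaves the O–C bond on the auxiliary side, as with o-nitrobenzyl glycosides. The acetal carbon keeps its configuration, and 28 is released in a neutral aprotic medium.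

**Further compounds**

F1 | step 4 | 6-tert-butyl 2-methyl 5-(dimethoxymethyl)-1-(triisopropylsilyloxy)-7-oxabicyclo[2.2.1]hepta-2,5-diene-2,6-dicarboxylate (racemic, transient) | COC(=O)C1=CC2OC1(O[Si](C(C)C)(C(C)C)C(C)C)C(C(=O)OC(C)(C)C)=C2C(OC)OC
F2 | step 4 | 1-tert-butyl 3-methyl 6-(dimethoxymethyl)-5-hydroxy-2-(triisopropylsilyloxy)benzene-1,3-dicarboxylate | COC(=O)c1cc(O)c(C(OC)OC)c(C(=O)OC(C)(C)C)c1O[Si](C(C)C)(C(C)C)C(C)C
F3 | step 15 | analogue of 24 with (E)-benzylideneaminooxy in place of bromine (transient) | CC(C)(C)OC(=O)c1c(C(OC)OC)c(Oc2c(C=O)c(OCOC)cc(C)c2C(=O)O)c(O/N=C/c3ccccc3)c(C=O)c1OCOC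
F4 | step 15 | 2-[5-(tert-butoxycarbonyl)-6-(dimethoxymethyl)-3-formyl-2-hydroxy-4-(methoxymethoxy)phenoxy]-3-formyl-4-(methoxymethoxy)-6-methylbenzoic acid | CC(C)(C)OC(=O)c1c(C(OC)OC)c(Oc2c(C=O)c(OCOC)cc(C)c2C(=O)O)c(O)c(C=O)c1OCOC
F5 | step 17 | O-[(R)-1-(2-nitrophenyl)ethyl] acetal of 28, acetal carbon S | Cc1cc(O)c(C=O)c2c1C(=O)Oc1c(C=O)c(O)c3c(c1O2)[C@@H](O[C@H](C)c4ccccc4[N+](=O)[O-])OC3=O
F6 | step 17 | O-[(R)-1-(2-nitrophenyl)ethyl] acetal, acetal carbon R | Cc1cc(O)c(C=O)c2c1C(=O)Oc1c(C=O)c(O)c3c(c1O2)[C@H](O[C@H](C)c4ccccc4[N+](=O)[O-])OC3=O
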